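## The problem

The target 16 is guibourtinidol-(4α→8)-epiafzelechin. An upper 5-deoxy flavan-3-ol (rings A, B, C; 7,4'-dihydroxy) is bonded from its C4 to C8 of a lower flavan-3-ol (rings D, E, F; 5,7,4'-trihydroxy). There are five stereocentres: upper C2 (R), C3 (S) and C4 (S), all trans, and lower C2 (R) and C3 (R), cis. Within the upper unit the C2/C3 pair can control C4, because a carbon nucleophile enters a C4 cation anti to the C3 oxygen. Nothing in one unit can control the other, so each half needs its own absolute control. The lower cis pair is the less stable arrangement, so it has to be set kinetically and then kept from ionizing at C2. Ring D must be substituted at the carbon next to O1 (C8) and not at C6, and electrophilic substitution on a finished lower flavan separates these two sites only by a preference. The six phenols are oxidation-prone, and the two benzylic C2–O bonds and the interflavan bond are acid-labile; the missing 5-oxygen in ring A makes that bond much sturdier than in procyanidins. The enabling feature is that lower C4 is a bare methylene and C4a is the only ring D carbon ortho to O1 that does not carry the upper unit. An aryl ether on O1 with a terminal epoxide can therefore close ring F by C4–C4a bond formation in one way only.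

## Retrosynthesis

**16 ⇒ 15.** The six O–benzyl bonds are cut last. Benzyl ethers are preferred to methyl or silyl ethers because they survive Lewis acids, hydride, Mitsunobu conditions and peroxide, and all fall in one neutral hydrogenolysis. The free lower 3-hydroxyl of 15 needs no protection.

**15 ⇒ 14.** Lower C4–C4a is cut, which opens ring F to the aryl epoxy ether 14. The neighbouring cuts are less attractive: cutting the interflavan bond here would bring back the C8/C6 question, and cutting O1–C2 would first require a three-carbon chain C-bonded to ring D. The precursor has one ring fewer and the same stereocentres. The forward reaction must open the epoxide at its terminal carbon (6-endo) without ionizing the C2–O bond.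

**14 ⇒ 11 + 13.** The ether bond between the ring D oxygen and lower C2 is cut. This divides the molecule into the upper unit carrying a phenol (11) and a three-carbon aryl epoxy alcohol (13), and it is the most convergent cut available. A Mitsunobu reaction is asked to proceed with clean inversion, so the erythro alcohol 13 becomes the threo ether that maps onto the 2,3-cis flavan.

**13 ⇒ 12 ⇒ 3.** Both stereocentres of 13 come from one Sharpless kinetic resolution of the racemic allylic alcohol 12, which is one Grignard addition away from aldehyde 3. This is shorter than any route that sets the carbinol and the epoxide separately.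

**11 ⇒ 9 + 10.** The upper C4–aryl bond is cut to the flavan-4-ol 9 and commercial phenol 10. Forming this bond on a simple phenol instead of a finished lower flavan leaves the ring F closure for later, where it is regiospecific. The forward Friedel–Crafts reaction must give the 3,4-trans product and must substitute 10 ortho to its hydroxyl.

**9 ⇒ 8 ⇒ 7.** Ketone reduction and O-benzylation are functional-group changes. The C3 benzyl ether is put on at the ketone stage, where the 3-hydroxyl is the only free hydroxyl. It is needed because a free upper 3-OH would compete in step 10 and could be displaced by the neighbouring ring D phenol.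

**7 ⇒ 5 ⇒ 4.** O1–C2 of ring C is cut to the epoxy ketone 5 (through the free phenol 6), and the epoxide is traced back to the chalcone 4. One asymmetric epoxidation then sets both C2 and C3 of the upper unit; C2 is inverted during ring closure and C3 is kept.

**4 ⇒ 2 + 3; 2 ⇒ 1.** The enone is cut by a Claisen–Schmidt condensation into the MOM-protected acetophenone 2 and aldehyde 3, which therefore serves both halves. The MOM group is placed on commercial 1 before the enone exists, so no 2'-hydroxychalcone that could cyclize to a flavanone is ever handled.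

## Roads not taken

**Alternative 1:** The cut is C3–C4 of the upper ring C. In the forward sense, keto aldehyde A2 would be treated with SmI2 (divalent samarium); the ketyl of the ring A/ring D diaryl ketone adds to the aldehyde and gives the cis-3,4-diol A1.
- Merits: the interflavan carbon is bonded to ring D from the start through a sturdy ketone, and the ring closure is reductive and neutral, so no acid touches the assembled dimer. In that respect it is safer than the chosen key step.
- Weak points: A1 has a tertiary benzylic hydroxyl at C4 that must be replaced by hydrogen with retention. Ionic reduction passes through the planar cation and hydride should enter anti to the C3 oxygen, which puts the aryl group cis to it, the wrong isomer. The aldehyde carbon of A2 is next to a benzylic, oxygen-bearing C2 that can epimerize. Making A2 needs the complete lower flavan acylated at C8, which brings back the C8/C6 question.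
- Comparison: the chosen plan has to accept a Lewis acid on a sensitive substrate, but it sets upper C4 directly with the usual anti selectivity, needs no deoxygenation and fixes the ring D regiochemistry by construction.

**Alternative 2:** Three bonds of ring C are cut at once: upper C4–lower C8, C3–C4 and O1–C2. In the forward sense the lower-unit aryl Grignard reagent A4 adds to the O-Boc salicylaldehyde A5. Boc transfer and loss of tert-butyl carbonate release an ortho-quinone methide, which the (E)-styrylboronate A6 traps in an endo [4+2] addition to give boronate A3. Oxidation of the C–B bond with retention would then give the 3-ol.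
- Merits: it is the most convergent of the four plans, and in step economy for ring C it is better than the chosen one. The E-alkene gives 2,3-trans and the endo mode gives 2,4-cis, which is the relative configuration needed.
- Weak points: the quinone methide is planar and achiral, and the stereocentres of A4 are far from the reacting carbon. The new ring should therefore form in both absolute senses, giving two diastereomers of A3 in similar amounts. A vinylboronate is also a weaker 2π partner for an electron-poor heterodiene than an enol ether or a plain styrene.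
- Comparison: the chosen plan is longer, but each half is made under reagent control (peptide-catalysed epoxidation, tartrate-controlled resolution), so the relation between the two units is defined.

**Alternative 3:** The cut is the aryl ether bond C8a–O1 of the upper ring C. In the forward sense bromo alcohol A8 would cyclize to the hepta-O-benzyl compound A7, either with zerovalent palladium from Pd2(dba)3 and a bulky biaryl phosphine or with CuI (monovalent copper) and a phenanthroline.
- Merits: every stereocentre is retained, the conditions are basic and not acidic, and the end game is the same single hydrogenolysis. The ring closure itself is arguably milder than the chosen cyclization.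
- Weak points: all of the difficulty moves into A8. It is an acyclic stereotriad whose central diarylmethine carbon is flanked by two ortho-substituted arenes, and no short, stereocontrolled route to it is evident. A secondary benzylic alkoxide bound to palladium can also undergo β-hydride elimination to the ketone.
- Comparison: the chosen plan takes its upper stereocentres from a cyclic cation with known facial bias and from one asymmetric epoxidation, which is far shorter than any route to A8.

Key step: step 11

Remark: compound 9 is drawn as the 3,4-trans alcohol expected from hydride reduction; the configuration at that carbon is erased when it ionizes in step 7, so its epimer would serve equally.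

## Route

Step 1
Reactants: 1 1-[4-(benzyloxy)-2-hydroxyphenyl]ethan-1-one
Product: 2 1-[4-(benzyloxy)-2-(methoxymethoxy)phenyl]ethan-1-one
Conditions: NaH, MOMCl, DMF, 0 °C to rt
Reagents that add atoms: chloromethyl methyl ether, COCCl
Why: Williamson-type O-alkylation; NaH breaks the hydrogen bond of the ortho-hydroxy ketone so the phenoxide is alkylated, and the acetal keeps the later peroxide epoxidation from turning into an Algar–Flynn–Oyamada oxidation.

Step 2
Reactants: 2 1-[4-(benzyloxy)-2-(methoxymethoxy)phenyl]ethan-1-one; 3 4-(benzyloxy)benzaldehyde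
Product: 4 (E)-1-[4-(benzyloxy)-2-(methoxymethoxy)phenyl]-3-[4-(benzyloxy)phenyl]prop-2-en-1-one
Conditions: KOH, EtOH/THF, rt
Reagents that add atoms: none
Why: Claisen–Schmidt condensation of a methyl ketone with a non-enolizable aldehyde; E1cB dehydration should give the E-enone, and the MOM ether prevents closure to a flavanone.

Step 3
Reactants: 4 (E)-1-[4-(benzyloxy)-2-(methoxymethoxy)phenyl]-3-[4-(benzyloxy)phenyl]prop-2-en-1-one
Product: 5 [(2R,3S)-3-[4-(benzyloxy)phenyl]oxiran-2-yl][4-(benzyloxy)-2-(methoxymethoxy)phenyl]methanone
Conditions: poly-L-leucine, urea–H2O2, DBU, THF, rt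
Reagents that add atoms: urea–hydrogen peroxide (supplies the epoxide oxygen), NC(N)=O.OO
Why: Juliá–Colonna epoxidation, a Weitz–Scheffer hydroperoxide addition inside the helical peptide; poly-L-leucine is known to give the (2R,3S)-epoxy ketone from E-chalcones, including 2'-alkoxymethoxy ones, and the trans geometry is kept.

Step 4
Reactants: 5 [(2R,3S)-3-[4-(benzyloxy)phenyl]oxiran-2-yl][4-(benzyloxy)-2-(methoxymethoxy)phenyl]methanone
Product: 7 (2R,3R)-7-(benzyloxy)-2-[4-(benzyloxy)phenyl]-3-hydroxy-2,3-dihydro-4H-chromen-4-one, via free phenol epoxide 6 (not isolated)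
Conditions: conc. HCl, MeOH/THF, 55 °C
Reagents that add atoms: none
Why: Acid methanolysis of the MOM acetal frees the phenol, which opens the protonated epoxide at the benzylic carbon (6-endo) with inversion while the C3–O bond is untouched, so C3 stays R and C2 becomes R; any cationic character at C2 also leads to the more stable 2,3-trans dihydroflavonol.

Step 5
Reactants: 7 (2R,3R)-7-(benzyloxy)-2-[4-(benzyloxy)phenyl]-3-hydroxy-2,3-dihydro-4H-chromen-4-one
Product: 8 (2R,3R)-3,7-bis(benzyloxy)-2-[4-(benzyloxy)phenyl]-2,3-dihydro-4H-chromen-4-one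
Conditions: BnOC(=NH)CCl3, TfOH (cat.), CH2Cl2/cyclohexane, 0 °C to rt
Reagents that add atoms: benzyl 2,2,2-trichloroacetimidate, N=C(OCc1ccccc1)C(Cl)(Cl)Cl
Why: Acid-catalysed O-benzylation with a trichloroacetimidate; avoiding base protects the β-aryloxy ketone from ring opening to the chalcone, C3 epimerization and oxidation to the flavonol.

Step 6
Reactants: 8 (2R,3R)-3,7-bis(benzyloxy)-2-[4-(benzyloxy)phenyl]-2,3-dihydro-4H-chromen-4-one
Product: 9 (2R,3S,4R)-3,7-bis(benzyloxy)-2-[4-(benzyloxy)phenyl]-3,4-dihydro-2H-chromen-4-ol
Conditions: NaBH4, THF/MeOH, 0 °C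
Reagents that add atoms: none
Why: Borohydride reduction of the aryl ketone; hydride should give mainly the 3,4-trans alcohol, and C2 and C3 are not affected (the C3 descriptor changes only because the priorities change).

Step 7
Reactants: 9 (2R,3S,4R)-3,7-bis(benzyloxy)-2-[4-(benzyloxy)phenyl]-3,4-dihydro-2H-chromen-4-ol; 10 3,5-bis(benzyloxy)phenol
Product: 11 2-[(2R,3S,4S)-3,7-bis(benzyloxy)-2-[4-(benzyloxy)phenyl]-3,4-dihydro-2H-chromen-4-yl]-3,5-bis(benzyloxy)phenol
Conditions: 10 (4 equiv), BF3·OEt2 (0.3 equiv), CH2Cl2, −40 to 0 °C
Reagents that add atoms: none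
Why: Friedel–Crafts alkylation through the C4 benzylic cation (stabilized by O1 and the para 7-benzyloxy group), attacked anti to the C3 benzyloxy group to set C4 as S (3,4-trans). Phenol 10 should react ortho to its hydroxyl, which offers two equivalent sites flanked by the small OH and is also reached by O-to-C return of any aryl ether formed first; the excess of 10 suppresses double alkylation.

Step 8
Reactants: 3 4-(benzyloxy)benzaldehyde
Product: 12 rac-1-[4-(benzyloxy)phenyl]prop-2-en-1-ol
Conditions: CH2=CHMgBr, THF, 0 °C; then aq. NH4Cl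
Reagents that add atoms: vinylmagnesium bromide, C=C[Mg]Br
Why: Grignard 1,2-addition to a non-enolizable aromatic aldehyde.

Step 9
Reactants: 12 rac-1-[4-(benzyloxy)phenyl]prop-2-en-1-ol
Product: 13 (S)-[4-(benzyloxy)phenyl][(2R)-oxiran-2-yl]methanol
Conditions: Ti(OiPr)4 (15 mol %), L-(+)-diisopropyl tartrate (18 mol %), t-BuOOH (0.55 equiv), 4 Å MS, CH2Cl2, −20 °C
Reagents that add atoms: tert-butyl hydroperoxide, CC(C)(C)OO
Why: Sharpless kinetic resolution; with L-(+)-tartrate the (R)-enantiomer of 12 is epoxidized fast on one alkene face to the erythro epoxy alcohol, R at the oxirane carbon and S at the carbinol (same spatial arrangement as (R)-12, the descriptor changes with the priorities). The reaction is stopped near half conversion and the slow (S)-enantiomer of 12 is separated.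

Step 10
Reactants: 11 2-[(2R,3S,4S)-3,7-bis(benzyloxy)-2-[4-(benzyloxy)phenyl]-3,4-dihydro-2H-chromen-4-yl]-3,5-bis(benzyloxy)phenol; 13 (S)-[4-(benzyloxy)phenyl][(2R)-oxiran-2-yl]methanol
Product: 14 (2R)-2-[(R)-{2-[(2R,3S,4S)-3,7-bis(benzyloxy)-2-[4-(benzyloxy)phenyl]-3,4-dihydro-2H-chromen-4-yl]-3,5-bis(benzyloxy)phenoxy}[4-(benzyloxy)phenyl]methyl]oxirane
Conditions: PPh3, DIAD, THF, 0 °C to rt
Reagents that add atoms: none
Why: Mitsunobu etherification; the phenoxide displaces the oxyphosphonium of the secondary alcohol with inversion (S to R), so the erythro alcohol becomes the threo ether. The neighbouring epoxide oxygen inductively disfavours benzylic ionization, and the epoxide is inert under these neutral conditions.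

Step 11
Reactants: 14 (2R)-2-[(R)-{2-[(2R,3S,4S)-3,7-bis(benzyloxy)-2-[4-(benzyloxy)phenyl]-3,4-dihydro-2H-chromen-4-yl]-3,5-bis(benzyloxy)phenoxy}[4-(benzyloxy)phenyl]methyl]oxirane
Product: 15 (2R,3R)-8-[(2R,3S,4S)-3,7-bis(benzyloxy)-2-[4-(benzyloxy)phenyl]-3,4-dihydro-2H-chromen-4-yl]-5,7-bis(benzyloxy)-2-[4-(benzyloxy)phenyl]-3,4-dihydro-2H-chromen-3-ol
Conditions: AuCl3 (5 mol %), AgOTf (15 mol %), CH2Cl2, 0 °C to rt
Reagents that add atoms: none
Why: AgOTf removes chloride from AuCl3 to give a cationic trivalent gold species that coordinates the oxirane oxygen of 14; the ring D carbon ortho to the ether oxygen and para to a benzyloxy group attacks the terminal CH2, and rearomatization gives the lower C4–C4a bond and the free C3 hydroxyl. The closest known reaction type is the Lewis-acid-catalysed intramolecular Friedel–Crafts cycloalkylation of aryl glycidyl ethers to chroman-3-ols, which extends to 2-aryl-substituted ethers of 3,5-dialkoxyphenols. Ring F closes in the 6-endo-tet mode. No stereocentre is formed: lower C2 (R) and C3 (R) come unchanged from 14 because neither the C2–O nor the C3–O bond is broken, so the threo ether becomes the 2,3-cis flavan-3-ol. Endo over exo opening is needed and should follow from SN2-like attack at the unhindered primary carbon; the exo path would have to attack a secondary carbon that is hindered and inductively deactivated by the adjacent C2–O bond, and would give a 2,3-dihydrobenzofuran. The regiochemistry of ring fusion is not a selectivity question, since the other ortho carbon already carries the upper unit and the third free ring D carbon is para to the ether oxygen. Survival of the lower C2–O bond and of the interflavan bond rests on a catalytic, weakly acidic promoter at low temperature and on the absence of a 5-oxygen in ring A.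

Step 12
Reactants: 15 (2R,3R)-8-[(2R,3S,4S)-3,7-bis(benzyloxy)-2-[4-(benzyloxy)phenyl]-3,4-dihydro-2H-chromen-4-yl]-5,7-bis(benzyloxy)-2-[4-(benzyloxy)phenyl]-3,4-dihydro-2H-chromen-3-ol
Product: 16 (2R,3R)-8-[(2R,3S,4S)-3,7-dihydroxy-2-(4-hydroxyphenyl)-3,4-dihydro-2H-chromen-4-yl]-2-(4-hydroxyphenyl)-3,4-dihydro-2H-chromene-3,5,7-triol
Conditions: H2 (1 atm), Pd(OH)2/C, THF/MeOH, rt
Reagents that add atoms: none
Why: Hydrogenolysis of the six benzyl ethers; at atmospheric pressure and room temperature the diarylmethine C4–C8 bond and the cyclic benzylic C2–O bonds should not be cleaved, and the neutral conditions leave all five stereocentres alone.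

## Compound list

1 | 1-[4-(benzyloxy)-2-hydroxyphenyl]ethan-1-one | CC(=O)c1ccc(OCc2ccccc2)cc1O | starting material
2 | 1-[4-(benzyloxy)-2-(methoxymethoxy)phenyl]ethan-1-one | CC(=O)c1ccc(OCc2ccccc2)cc1OCOC | intermediate
3 | 4-(benzyloxy)benzaldehyde | O=Cc1ccc(OCc2ccccc2)cc1 | starting material
4 | (E)-1-[4-(benzyloxy)-2-(methoxymethoxy)phenyl]-3-[4-(benzyloxy)phenyl]prop-2-en-1-one | COCOc1cc(OCc2ccccc2)ccc1C(=O)/C=C/c1ccc(OCc2ccccc2)cc1 | intermediate
5 | [(2R,3S)-3-[4-(benzyloxy)phenyl]oxiran-2-yl][4-(benzyloxy)-2-(methoxymethoxy)phenyl]methanone | COCOc1cc(OCc2ccccc2)ccc1C(=O)[C@@H]1O[C@H]1c1ccc(OCc2ccccc2)cc1 | intermediate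
6 | [(2R,3S)-3-[4-(benzyloxy)phenyl]oxiran-2-yl][4-(benzyloxy)-2-hydroxyphenyl]methanone | Oc1cc(OCc2ccccc2)ccc1C(=O)[C@@H]1O[C@H]1c1ccc(OCc2ccccc2)cc1 | intermediate (not isolated)
7 | (2R,3R)-7-(benzyloxy)-2-[4-(benzyloxy)phenyl]-3-hydroxy-2,3-dihydro-4H-chromen-4-one | O=C1[C@H](O)[C@@H](c2ccc(OCc3ccccc3)cc2)Oc2cc(OCc3ccccc3)ccc12 | intermediate
8 | (2R,3R)-3,7-bis(benzyloxy)-2-[4-(benzyloxy)phenyl]-2,3-dihydro-4H-chromen-4-one | O=C1[C@H](OCc2ccccc2)[C@@H](c2ccc(OCc3ccccc3)cc2)Oc2cc(OCc3ccccc3)ccc12 | intermediate
9 | (2R,3S,4R)-3,7-bis(benzyloxy)-2-[4-(benzyloxy)phenyl]-3,4-dihydro-2H-chromen-4-ol | c1ccccc1COc1ccc([C@H]2Oc3cc(OCc4ccccc4)ccc3[C@@H](O)[C@@H]2OCc2ccccc2)cc1 | intermediate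
10 | 3,5-bis(benzyloxy)phenol | Oc1cc(OCc2ccccc2)cc(OCc2ccccc2)c1 | starting material
11 | 2-[(2R,3S,4S)-3,7-bis(benzyloxy)-2-[4-(benzyloxy)phenyl]-3,4-dihydro-2H-chromen-4-yl]-3,5-bis(benzyloxy)phenol | c1ccccc1COc1ccc([C@H]2Oc3cc(OCc4ccccc4)ccc3[C@@H](c3c(OCc4ccccc4)cc(OCc4ccccc4)cc3O)[C@@H]2OCc2ccccc2)cc1 | intermediate
12 | rac-1-[4-(benzyloxy)phenyl]prop-2-en-1-ol | C=CC(O)c1ccc(OCc2ccccc2)cc1 | intermediate
13 | (S)-[4-(benzyloxy)phenyl][(2R)-oxiran-2-yl]methanol | O[C@@H](c1ccc(OCc2ccccc2)cc1)[C@H]1CO1 | intermediate
14 | (2R)-2-[(R)-{2-[(2R,3S,4S)-3,7-bis(benzyloxy)-2-[4-(benzyloxy)phenyl]-3,4-dihydro-2H-chromen-4-yl]-3,5-bis(benzyloxy)phenoxy}[4-(benzyloxy)phenyl]methyl]oxirane | c1ccccc1COc1ccc([C@H]2Oc3cc(OCc4ccccc4)ccc3[C@@H](c3c(OCc4ccccc4)cc(OCc4ccccc4)cc3O[C@H](c3ccc(OCc4ccccc4)cc3)[C@H]3CO3)[C@@H]2OCc2ccccc2)cc1 | intermediate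
15 | (2R,3R)-8-[(2R,3S,4S)-3,7-bis(benzyloxy)-2-[4-(benzyloxy)phenyl]-3,4-dihydro-2H-chromen-4-yl]-5,7-bis(benzyloxy)-2-[4-(benzyloxy)phenyl]-3,4-dihydro-2H-chromen-3-ol | c1ccccc1COc1ccc([C@H]2Oc3cc(OCc4ccccc4)ccc3[C@@H](c3c(OCc4ccccc4)cc(OCc4ccccc4)c4c3O[C@H](c3ccc(OCc5ccccc5)cc3)[C@H](O)C4)[C@@H]2OCc2ccccc2)cc1 | intermediate
16 | (2R,3R)-8-[(2R,3S,4S)-3,7-dihydroxy-2-(4-hydroxyphenyl)-3,4-dihydro-2H-chromen-4-yl]-2-(4-hydroxyphenyl)-3,4-dihydro-2H-chromene-3,5,7-triol | Oc1ccc([C@H]2Oc3cc(O)ccc3[C@@H](c3c(O)cc(O)c4c3O[C@H](c3ccc(O)cc3)[C@H](O)C4)[C@@H]2O)cc1 | target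

## Step count and least certain steps

Total: 12 steps. Longest linear sequence: 10 steps (steps 1–7, then 10–12); the two-step branch (steps 8–9) joins at step 10.

**Step 11 (key step).**
- What may go wrong: the Lewis acid may ionize the lower C2–O bond, a 4-alkoxybenzylic aryl ether, in competition with epoxide activation. That would erode the cis relationship or release phenol 11. Capture of the activated epoxide by triflate or chloride, or exo opening, are further risks. All of these are more likely than in simple cases because the substrate is large, crowded around ring D and slow to reach the reactive conformation.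
- Fallback: it sets out from 10 and 13 and returns at 15. Mitsunobu etherification of the unhindered phenol 10 with 13 (PPh3, DIAD) should give (2R)-2-[(R)-[3,5-bis(benzyloxy)phenoxy][4-(benzyloxy)phenyl]methyl]oxirane F1. The same gold-catalysed cyclization, now on a small ether of the kind for which it is established, should give (2R,3R)-5,7-bis(benzyloxy)-2-[4-(benzyloxy)phenyl]-3,4-dihydro-2H-chromen-3-ol F2. Friedel–Crafts coupling of 9 with F2 (BF3·OEt2, CH2Cl2) then forms the interflavan bond last and gives 15.
- Cost and side benefit: ring D regiochemistry is no longer guaranteed and depends on the usual C8-over-C6 preference. The detour also moves the Mitsunobu reaction away from the hindered phenol 11, should step 10 prove sluggish.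

**Step 7.**
- What may go wrong: substitution of 10 at the carbon para to the hydroxyl (between the two benzyloxy groups), a second alkylation of the product, or incomplete facial control at C4. The two activated sites of 10 differ only by sterics and statistics.
- Fallback: it sets out from 9 and returns at 11. Benzene-1,3,5-triol is used as the nucleophile (excess, BF3·OEt2 or cat. HCl, dioxane); all of its ring carbons are equivalent, so only one constitution can form, 2-[(2R,3S,4S)-3,7-bis(benzyloxy)-2-[4-(benzyloxy)phenyl]-3,4-dihydro-2H-chromen-4-yl]benzene-1,3,5-triol F3. Controlled benzylation (BnBr, 2 equiv, K2CO3, DMF) should take the unhindered para hydroxyl first and then one of the two equivalent ortho hydroxyls, giving 11.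
- Cost: the second benzylation is partly statistical. Under-benzylated material can be recycled; over-benzylated material is lost.

**Step 4.**
- What may go wrong: methanol may open the epoxide at the benzylic carbon without ring closure following, or the electron-rich 4-benzyloxyphenyl group may undergo a 1,2-shift toward an isoflavonoid skeleton.

## Further compounds

F1 | step 11 | (2R)-2-[(R)-[3,5-bis(benzyloxy)phenoxy][4-(benzyloxy)phenyl]methyl]oxirane | c1ccccc1COc1cc(OCc2ccccc2)cc(O[C@H](c2ccc(OCc3ccccc3)cc2)[C@H]2CO2)c1
F2 | step 11 | (2R,3R)-5,7-bis(benzyloxy)-2-[4-(benzyloxy)phenyl]-3,4-dihydro-2H-chromen-3-ol | c1c(OCc3ccccc3)cc(OCc3ccccc3)c2c1O[C@H](c1ccc(OCc3ccccc3)cc1)[C@H](O)C2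
F3 | step 7 | 2-[(2R,3S,4S)-3,7-bis(benzyloxy)-2-[4-(benzyloxy)phenyl]-3,4-dihydro-2H-chromen-4-yl]benzene-1,3,5-triol | c1ccccc1COc1ccc([C@H]2Oc3cc(OCc4ccccc4)ccc3[C@@H](c3c(O)cc(O)cc3O)[C@@H]2OCc2ccccc2)cc1
A1 | alternative 1 | hexa-O-benzyl 4-hydroxy derivative of the target (upper ring C as cis-3,4-diol with tertiary 4-hydroxyl, lower 3-O-benzyl) | c9ccccc9COc1ccc([C@H]2Oc3cc(OCc9ccccc9)ccc3[C@@](O)(c3c(OCc9ccccc9)cc(OCc9ccccc9)c4c3O[C@H](c3ccc(OCc9ccccc9)cc3)[C@H](OCc9ccccc9)C4)[C@@H]2O)cc1
A2 | alternative 1 | (R)-2-[5-(benzyloxy)-2-{[(2R,3R)-3,5,7-tris(benzyloxy)-2-[4-(benzyloxy)phenyl]-3,4-dihydro-2H-chromen-8-yl]carbonyl}phenoxy]-2-[4-(benzyloxy)phenyl]acetaldehyde | c9ccccc9COc1ccc([C@H](C=O)Oc3cc(OCc9ccccc9)ccc3C(=O)c3c(OCc9ccccc9)cc(OCc9ccccc9)c4c3O[C@H](c3ccc(OCc9ccccc9)cc3)[C@H](OCc9ccccc9)C4)cc1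
A3 | alternative 2 | hexa-O-benzyl 3-deoxy-3-(4,4,5,5-tetramethyl-1,3,2-dioxaborolan-2-yl) analogue of the target | c9ccccc9COc1ccc([C@H]2Oc3cc(OCc9ccccc9)ccc3[C@@H](c3c(OCc9ccccc9)cc(OCc9ccccc9)c4c3O[C@H](c3ccc(OCc9ccccc9)cc3)[C@H](OCc9ccccc9)C4)[C@@H]2B5OC(C)(C)C(C)(C)O5)cc1
A4 | alternative 2 | [(2R,3R)-3,5,7-tris(benzyloxy)-2-[4-(benzyloxy)phenyl]-3,4-dihydro-2H-chromen-8-yl]magnesium bromide | Br[Mg]c1c(OCc9ccccc9)cc(OCc9ccccc9)c2c1O[C@H](c1ccc(OCc9ccccc9)cc1)[C@H](OCc9ccccc9)C2
A5 | alternative 2 | 5-(benzyloxy)-2-formylphenyl tert-butyl carbonate | O=Cc1ccc(OCc2ccccc2)cc1OC(=O)OC(C)(C)C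
A6 | alternative 2 | (E)-2-[4-(benzyloxy)styryl]-4,4,5,5-tetramethyl-1,3,2-dioxaborolane | CC1(C)OB(/C=C/c2ccc(OCc3ccccc3)cc2)OC1(C)C
A7 | alternative 3 | hepta-O-benzyl target | c9ccccc9COc1ccc([C@H]2Oc3cc(OCc9ccccc9)ccc3[C@@H](c3c(OCc9ccccc9)cc(OCc9ccccc9)c4c3O[C@H](c3ccc(OCc9ccccc9)cc3)[C@H](OCc9ccccc9)C4)[C@@H]2OCc9ccccc9)cc1
A8 | alternative 3 | (1R,2S,3R)-2-(benzyloxy)-3-[4-(benzyloxy)-2-bromophenyl]-1-[4-(benzyloxy)phenyl]-3-[(2R,3R)-3,5,7-tris(benzyloxy)-2-[4-(benzyloxy)phenyl]-3,4-dihydro-2H-chromen-8-yl]propan-1-ol | c9ccccc9COc1ccc([C@@H](O)[C@@H](OCc9ccccc9)[C@H](c3c(OCc9ccccc9)cc(OCc9ccccc9)c4c3O[C@H](c3ccc(OCc9ccccc9)cc3)[C@H](OCc9ccccc9)C4)c3ccc(OCc9ccccc9)cc3Br)cc1
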